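**Retrosynthetic overview**

1. The target comes from gem-diprenylation of the only free ring CH2 of the unprenylated spiro acetyl-trione. That trione comes, in the key step, from a hydrindane acyl imidazole carrying a bridged lactone plus pentane-2,4-dione: the diketone dianion is C-acylated at its terminal carbon, and the triketone so formed closes onto the lactone carbonyl (Dieckmann-type Claisen), which builds the whole trione ring and opens the lactone.
2. Enabling feature (hydrindane locants: C1 and C4 = methyl carbinol carbons, C3a/C7a = ring fusion, C6 = spiro carbon): the axial tertiary oxygen on C4 of the cyclohexane ring is cis and 1,3-diaxial to the one C6 carbonyl carbon that is bonded to the acetyl-bearing carbon of the trione ring. Joined as a γ-lactone bridge (6-oxabicyclo[3.2.1]octan-7-one, a ring absent from the target), they make the two carbonyl carbons on C6 chemically different, so the spiro configuration is fixed before the trione ring exists.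
3. The lactone comes from a (2-hydroxy-2-methyl-5-isopropenylcyclopentyl)methyl malonate by Mn(OAc)3 oxidative 6-endo radical cyclisation with capture of the tertiary cation by the axial ester (closes the cyclohexane ring, sets C4 and C6).
4. The malonate comes from an epoxy aldehyde (Knoevenagel, palladium/formate hydrogenolysis with inversion at C7a, conjugate reduction), itself from a cyclopentenecarbaldehyde made from (+)-limonene oxide (chiral pool, supplies C3a; C1 from epoxidation anti to isopropenyl).
5. Ring order: cyclopentane (step 2), cyclohexane of the hydrindane together with the temporary lactone (step 7), trione ring last (step 10).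

Key step: step 10

Assumption: the target is drawn as one enol tautomer of a 2-acylcyclohexane-1,3,5-trione; the route should deliver the tautomeric mixture that the compound itself adopts, and the descriptors given for the spiro carbon refer to the tautomer drawn.

**Route**

Step 1
Reactants: 1 (+)-limonene 1,2-oxide [(4R), commercial cis/trans mixture]
Product: 3 (3R)-6-oxo-3-(prop-1-en-2-yl)heptanal, via limonene-1,2-diol 2 (not isolated)
Conditions: H5IO6 (1.2 equiv), THF/H2O, 0 °C → rt
Reagents that add atoms: water (O)
Why: Acid-promoted epoxide hydrolysis to the glycol 2 and periodate glycol cleavage in the same flask open the six-membered ring between its two oxygenated carbons; both epoxide diastereomers converge, and the isopropenyl group and the stereocentre (the future C3a) are untouched.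

Step 2
Reactants: 3 (3R)-6-oxo-3-(prop-1-en-2-yl)heptanal
Product: 4 (5S)-2-methyl-5-(prop-1-en-2-yl)cyclopent-1-ene-1-carbaldehyde
Conditions: piperidine (0.3 equiv), AcOH (0.3 equiv), toluene, reflux (Dean–Stark)
Reagents that add atoms: none
Why: Intramolecular aldol condensation under secondary-amine catalysis: the aldehyde reacts as its piperidine enamine with the methyl ketone and the aldol dehydrates, which directs closure to the cyclopentene-carbaldehyde (not the isomeric acetylcyclopentene) and leaves the stereocentre, which is attached to the α-carbon of the enal and is not a γ-position, unchanged.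

Step 3
Reactants: 4 (5S)-2-methyl-5-(prop-1-en-2-yl)cyclopent-1-ene-1-carbaldehyde
Product: 5 (1S,2S,5R)-5-methyl-2-(prop-1-en-2-yl)-6-oxabicyclo[3.1.0]hexane-1-carbaldehyde
Conditions: 30% aq. H2O2, NaOH (cat.), MeOH, 0 °C
Reagents that add atoms: hydrogen peroxide (OO)
Why: Weitz–Scheffer nucleophilic epoxidation: hydroperoxide adds to the β-carbon and the enolate closes on oxygen from the ring face opposite to the isopropenyl group on the neighbouring carbon (as in the alkaline epoxidation of carvone), which sets the C–O bond of the future C1 carbinol, while the electron-rich isopropenyl alkene does not react with the peroxide anion.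

Step 4
Reactants: 5 (1S,2S,5R)-5-methyl-2-(prop-1-en-2-yl)-6-oxabicyclo[3.1.0]hexane-1-carbaldehyde; 6 dibenzyl malonate
Product: 7 dibenzyl 2-{[(1S,2S,5R)-5-methyl-2-(prop-1-en-2-yl)-6-oxabicyclo[3.1.0]hexan-1-yl]methylidene}propanedioate
Conditions: piperidine (cat.), AcOH (cat.), toluene, 4 Å molecular sieves, 60 °C
Reagents that add atoms: none
Why: Knoevenagel condensation of a non-enolisable aldehyde, activated by its α-oxygen, with a malonate under piperidinium acetate catalysis; no stereocentre is touched and the tetrasubstituted epoxide is too hindered to be opened by the amine.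

Step 5
Reactants: 7 dibenzyl 2-{[(1S,2S,5R)-5-methyl-2-(prop-1-en-2-yl)-6-oxabicyclo[3.1.0]hexan-1-yl]methylidene}propanedioate
Product: 8 dibenzyl 2-{[(1S,2R,5R)-2-hydroxy-2-methyl-5-(prop-1-en-2-yl)cyclopentyl]methylidene}propanedioate
Conditions: Pd2(dba)3·CHCl3 (2.5 mol%), n-Bu3P (5 mol%), HCO2H (3 equiv), Et3N (2 equiv), 1,4-dioxane, rt
Reagents that add atoms: none
Why: Palladium-catalysed formate hydrogenolysis of an alkenyl oxirane: zerovalent palladium ionises the allylic C–O bond anti to oxygen, the formate on the π-allyl palladium alkoxide loses CO2, and the hydride passes from the metal to the ring carbon, so hydrogen enters with inversion at C7a, the side chain ends up trans to the isopropenyl group and cis to the tertiary hydroxyl, and the conjugated alkylidene malonate is kept.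

Step 6
Reactants: 8 dibenzyl 2-{[(1S,2R,5R)-2-hydroxy-2-methyl-5-(prop-1-en-2-yl)cyclopentyl]methylidene}propanedioate
Product: 9 dibenzyl 2-{[(1S,2R,5R)-2-hydroxy-2-methyl-5-(prop-1-en-2-yl)cyclopentyl]methyl}propanedioate
Conditions: NaBH4 (1.1 equiv), THF/EtOH, 0 °C
Reagents that add atoms: none
Why: Conjugate (1,4) hydride reduction of an alkylidene malonate by borohydride, which stops at the malonate enolate and leaves the esters, the 1,1-disubstituted alkene and all stereocentres alone.

Step 7
Reactants: 9 dibenzyl 2-{[(1S,2R,5R)-2-hydroxy-2-methyl-5-(prop-1-en-2-yl)cyclopentyl]methyl}propanedioate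
Product: 10 benzyl (1S,2R,5R,6S,8S)-5-hydroxy-1,5-dimethyl-9-oxo-10-oxatricyclo[6.2.1.0^{2,6}]undecane-8-carboxylate
Conditions: Mn(OAc)3·2H2O (2.2 equiv), AcOH, 60 °C
Reagents that add atoms: none
Why: Oxidative free-radical cyclisation with Mn(OAc)3: the trivalent manganese enolate gives the malonyl radical, which adds 6-endo to the CH2 end of the isopropenyl group (5-exo would need a trans-fused bicyclo[3.3.0]octane), the tertiary radical is oxidised to the C4 cation, and the axial ester carbonyl captures it with loss of benzyl as benzyl acetate; because only the ester that is axial on the locked chair of the trans-hydrindane can reach C4, the C4–O bond (trans to H-3a) and the C6 configuration are set together.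

Step 8
Reactants: 10 benzyl (1S,2R,5R,6S,8S)-5-hydroxy-1,5-dimethyl-9-oxo-10-oxatricyclo[6.2.1.0^{2,6}]undecane-8-carboxylate
Product: 11 (1S,2R,5R,6S,8S)-5-hydroxy-1,5-dimethyl-9-oxo-10-oxatricyclo[6.2.1.0^{2,6}]undecane-8-carboxylic acid
Conditions: H2 (1 atm), 10% Pd/C, EtOAc, rt
Reagents that add atoms: none
Why: Catalytic hydrogenolysis of the benzyl ester; no alkene remains at this stage, and the lactone and the tertiary alcohol are inert.

Step 9
Reactants: 11 (1S,2R,5R,6S,8S)-5-hydroxy-1,5-dimethyl-9-oxo-10-oxatricyclo[6.2.1.0^{2,6}]undecane-8-carboxylic acid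
Product: 12 (1S,2R,5R,6S,8S)-5-hydroxy-8-(1H-imidazole-1-carbonyl)-1,5-dimethyl-10-oxatricyclo[6.2.1.0^{2,6}]undecan-9-one
Conditions: CDI (1.2 equiv), THF, rt
Reagents that add atoms: 1,1'-carbonyldiimidazole, CDI (O=C(n1ccnc1)n1ccnc1)
Why: Activation of the acid as its N-acylimidazole with CDI (acyl transfer with loss of CO2); the tertiary C1 hydroxyl does not react with CDI at room temperature and cannot reach the acyl group.

Step 10
Reactants: 12 (1S,2R,5R,6S,8S)-5-hydroxy-8-(1H-imidazole-1-carbonyl)-1,5-dimethyl-10-oxatricyclo[6.2.1.0^{2,6}]undecan-9-one; 13 pentane-2,4-dione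
Product: 16 (1S,3'R,3a'S,7'S,7a'R)-3-acetyl-3',4,7'-trihydroxy-3',7'-dimethyl-1',2',3',3a',4',6',7',7a'-octahydrospiro[cyclohex-3-ene-1,5'-indene]-2,6-dione, via dilithium pentane-2,4-dione dianion 14 (not isolated), via lactone triketone 15 (not isolated)
Conditions: 13 (3.2 equiv), LiN(iPr)2 (6.4 equiv), THF, 0 °C; then 12, −78 °C → 50 °C; aq. HCl
Reagents that add atoms: none
Why: The terminal carbanion of dianion 14 attacks the acyl imidazole carbonyl of 12, which is far more electrophilic than the lactone, to give triketone 15 as its dienolate; on warming, the central carbon between the two outer carbonyls of 15 attacks the lactone carbonyl, the tertiary C4 alkoxide leaves, and the triacylmethane that results is deprotonated at once, which pulls the sequence to 16. The closest known reaction types are the terminal C-acylation of β-diketone dianions and the Claisen cyclisation of 3,5,7-triketo esters to acylphloroglucinols, here with a lactone as the ester. The trione ring closes in a 6-(enolendo)-exo-trig Dieckmann mode, and the same bond formation opens the strained 6-oxabicyclo[3.2.1]octanone bridge and frees the C4 hydroxyl. No new stereocentre is formed: the spiro carbon C6 was fixed in step 7, and the step only converts its two already different acyl carbons into the two different ring carbonyls, the one cis to C4–OH ending next to the acetyl-bearing carbon. The selectivity needed is the order of the two acylations, terminal carbon on the carbonyl that will neighbour the future diprenyl carbon and central carbon on the lactone; it is secured by the reactivity gap between acyl imidazole and lactone, by ring size (attack of the other enolate carbon would give a four-membered ring), and by the absence of any enolisable hydrogen in 12 (C6 is quaternary and a bridgehead), so neither proton transfer nor retro-Claisen cleavage at C6 can compete.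

Step 11
Reactants: 16 (1S,3'R,3a'S,7'S,7a'R)-3-acetyl-3',4,7'-trihydroxy-3',7'-dimethyl-1',2',3',3a',4',6',7',7a'-octahydrospiro[cyclohex-3-ene-1,5'-indene]-2,6-dione; 17 1-bromo-3-methylbut-2-ene (prenyl bromide)
Product: 18 (1S,3'R,3a'S,7'S,7a'R)-5-acetyl-3',4,7'-trihydroxy-3',7'-dimethyl-3,3-bis(3-methylbut-2-en-1-yl)-1',2',3',3a',4',6',7',7a'-octahydrospiro[cyclohex-4-ene-1,5'-indene]-2,6-dione
Conditions: NaOMe (3 equiv), 17 (2.5 equiv), MeOH, 0 °C → rt
Reagents that add atoms: none
Why: C-Alkylation of the vinylogous-acid enolate of an acylphloroglucinol-type trione with prenyl bromide in methanolic methoxide, the classical gem-diprenylation that converts deoxyhumulones into lupulones: the CH2 between two carbonyls is the only free nucleophilic carbon, it is alkylated twice, and no stereocentre is formed or disturbed.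

**Compound list**

1 | (+)-limonene 1,2-oxide, (4R)-1-methyl-4-(prop-1-en-2-yl)-7-oxabicyclo[4.1.0]heptane (cis/trans mixture at the epoxide) | CC12OC1C[C@@H](CC2)C(C)=C | starting material
2 | (4R)-1-methyl-4-(prop-1-en-2-yl)cyclohexane-1,2-diol (limonene-1,2-diol) | CC(=C)[C@@H]1CCC(C)(O)C(O)C1 | intermediate
3 | (3R)-6-oxo-3-(prop-1-en-2-yl)heptanal | CC(=O)CC[C@H](CC=O)C(C)=C | intermediate
4 | (5S)-2-methyl-5-(prop-1-en-2-yl)cyclopent-1-ene-1-carbaldehyde | O=CC1=C(C)CC[C@H]1C(C)=C | intermediate
5 | (1S,2S,5R)-5-methyl-2-(prop-1-en-2-yl)-6-oxabicyclo[3.1.0]hexane-1-carbaldehyde | O=C[C@@]12O[C@]1(C)CC[C@H]2C(C)=C | intermediate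
6 | dibenzyl propanedioate (dibenzyl malonate) | O=C(CC(=O)OCc1ccccc1)OCc1ccccc1 | starting material
7 | dibenzyl 2-{[(1S,2S,5R)-5-methyl-2-(prop-1-en-2-yl)-6-oxabicyclo[3.1.0]hexan-1-yl]methylidene}propanedioate | O=C(OCc1ccccc1)C(C(=O)OCc1ccccc1)=C[C@@]12O[C@]1(C)CC[C@H]2C(C)=C | intermediate
8 | dibenzyl 2-{[(1S,2R,5R)-2-hydroxy-2-methyl-5-(prop-1-en-2-yl)cyclopentyl]methylidene}propanedioate | O=C(OCc1ccccc1)C(C(=O)OCc1ccccc1)=C[C@@H]1[C@](C)(O)CC[C@H]1C(C)=C | intermediate
9 | dibenzyl 2-{[(1S,2R,5R)-2-hydroxy-2-methyl-5-(prop-1-en-2-yl)cyclopentyl]methyl}propanedioate | O=C(OCc1ccccc1)C(C(=O)OCc1ccccc1)C[C@@H]1[C@](C)(O)CC[C@H]1C(C)=C | intermediate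
10 | benzyl (1S,2R,5R,6S,8S)-5-hydroxy-1,5-dimethyl-9-oxo-10-oxatricyclo[6.2.1.0^{2,6}]undecane-8-carboxylate | O=C(OCc1ccccc1)[C@@]23C[C@H]4[C@@H](CC[C@@]4(C)O)[C@@](C)(OC2=O)C3 | intermediate
11 | (1S,2R,5R,6S,8S)-5-hydroxy-1,5-dimethyl-9-oxo-10-oxatricyclo[6.2.1.0^{2,6}]undecane-8-carboxylic acid | OC(=O)[C@@]23C[C@H]4[C@@H](CC[C@@]4(C)O)[C@@](C)(OC2=O)C3 | intermediate
12 | (1S,2R,5R,6S,8S)-5-hydroxy-8-(1H-imidazole-1-carbonyl)-1,5-dimethyl-10-oxatricyclo[6.2.1.0^{2,6}]undecan-9-one | O=C(n1ccnc1)[C@@]23C[C@H]4[C@@H](CC[C@@]4(C)O)[C@@](C)(OC2=O)C3 | intermediate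
13 | pentane-2,4-dione | CC(=O)CC(C)=O | starting material
14 | dilithium pentane-2,4-dione dianion (1,3-dilithio) | [Li+].[Li+].[CH2-]C(=O)[CH-]C(C)=O | intermediate
15 | 1-[(1S,2R,5R,6S,8S)-5-hydroxy-1,5-dimethyl-9-oxo-10-oxatricyclo[6.2.1.0^{2,6}]undecan-8-yl]hexane-1,3,5-trione (present as its lithium dienolate) | CC(=O)CC(=O)CC(=O)[C@@]23C[C@H]4[C@@H](CC[C@@]4(C)O)[C@@](C)(OC2=O)C3 | intermediate
16 | (1S,3'R,3a'S,7'S,7a'R)-3-acetyl-3',4,7'-trihydroxy-3',7'-dimethyl-1',2',3',3a',4',6',7',7a'-octahydrospiro[cyclohex-3-ene-1,5'-indene]-2,6-dione | CC(=O)C1=C(O)CC(=O)[C@@]2(C[C@H]3[C@@H](CC[C@@]3(C)O)[C@@](C)(O)C2)C1=O | intermediate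
17 | 1-bromo-3-methylbut-2-ene (prenyl bromide) | CC(C)=CCBr | starting material
18 | (1S,3'R,3a'S,7'S,7a'R)-5-acetyl-3',4,7'-trihydroxy-3',7'-dimethyl-3,3-bis(3-methylbut-2-en-1-yl)-1',2',3',3a',4',6',7',7a'-octahydrospiro[cyclohex-4-ene-1,5'-indene]-2,6-dione (CNP0266834.3) | CC(=O)C1=C(O)C(CC=C(C)C)(CC=C(C)C)C(=O)[C@@]2(C[C@H]3[C@@H](CC[C@@]3(C)O)[C@@](C)(O)C2)C1=O | target

**Step count and risks**

Total steps: 11. Longest linear sequence: 11 steps (1 to 18); the other building blocks (6, 13, 17) are commercial.

Steps most likely to fail: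

1. Step 10. The ring-closing Claisen attack on the hindered lactone carbonyl may stall at the open-chain triketone dienolate, which on acidic work-up would cyclise through oxygen to a 4-pyranone. The fallback sets out from 12 and comes back at 18. Decarboxylative Claisen homologation of 12 with magnesium methyl malonate (potassium methyl malonate, MgCl2, Et3N, THF) should give the β-keto ester methyl 3-[(1S,2R,5R,6S,8S)-5-hydroxy-1,5-dimethyl-9-oxo-10-oxatricyclo[6.2.1.0^{2,6}]undecan-8-yl]-3-oxopropanoate F1. Double C-prenylation with 17 (K2CO3, acetone, reflux) should give methyl 2-{[(1S,2R,5R,6S,8S)-5-hydroxy-1,5-dimethyl-9-oxo-10-oxatricyclo[6.2.1.0^{2,6}]undecan-8-yl]carbonyl}-5-methyl-2-(3-methylbut-2-en-1-yl)hex-4-enoate F2. Excess lithium enolate of acetone (acetone, LiN(iPr)2, THF, −78 °C → rt) is then acylated twice at the same carbon, by the lactone and by the methyl ester (Claisen condensation, then ring-closing Claisen of the β-diketone enolate). Because one carbon bridges both acyl groups, the order of the two events is immaterial; this gives 18 directly and makes step 11 unnecessary.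

2. Step 11. Alkylation at enol oxygen and an incomplete second alkylation at the hindered ring carbon may outrun clean gem-C-prenylation. The fallback sets out from 16 and comes back at 18. Palladium-catalysed double C-allylation (allyl methyl carbonate, Pd(PPh3)4, THF, rt) uses a soft π-allyl electrophile, and any O-allyl enol ether can still be moved to carbon by Claisen rearrangement. It should give the gem-diallyl compound (1S,3'R,3a'S,7'S,7a'R)-5-acetyl-3',4,7'-trihydroxy-3',7'-dimethyl-3,3-di(prop-2-en-1-yl)-1',2',3',3a',4',6',7',7a'-octahydrospiro[cyclohex-4-ene-1,5'-indene]-2,6-dione F3. Cross-metathesis of both terminal alkenes with 2-methylbut-2-ene (second-generation Grubbs catalyst, CH2Cl2, 40 °C) turns allyl into prenyl and returns to 18.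

3. Step 7. After the 6-endo closure the tertiary cation may lose a proton or take up acetate faster than the axial ester captures it, and the free C1 hydroxyl may transesterify onto the malonate before the radical forms. The fallback sets out from 9 and comes back at 10. Bromination of the malonate carbon (NaH, then N-bromosuccinimide, THF, 0 °C) should give dibenzyl 2-bromo-2-{[(1S,2R,5R)-2-hydroxy-2-methyl-5-(prop-1-en-2-yl)cyclopentyl]methyl}propanedioate F4. Bromine atom-transfer radical cyclisation (Et3B, air, benzene, rt) in the same 6-endo mode should give the tertiary bromide dibenzyl (3R,3aS,7aR)-7-bromo-3-hydroxy-3,7-dimethyl-1,2,3,3a,4,6,7,7a-octahydro-5H-indene-5,5-dicarboxylate F5 (both C7 epimers). Warming F5 in MeCN with NaHCO3 ionises the C–Br bond of either epimer, and the axial ester closes on the cation with loss of benzyl bromide, which returns to 10 without acid or a metal oxidant.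

Further compounds
F1 | step 10 | methyl 3-[(1S,2R,5R,6S,8S)-5-hydroxy-1,5-dimethyl-9-oxo-10-oxatricyclo[6.2.1.0^{2,6}]undecan-8-yl]-3-oxopropanoate | COC(=O)CC(=O)[C@@]23C[C@H]4[C@@H](CC[C@@]4(C)O)[C@@](C)(OC2=O)C3
F2 | step 10 | methyl 2-{[(1S,2R,5R,6S,8S)-5-hydroxy-1,5-dimethyl-9-oxo-10-oxatricyclo[6.2.1.0^{2,6}]undecan-8-yl]carbonyl}-5-methyl-2-(3-methylbut-2-en-1-yl)hex-4-enoate | COC(=O)C(CC=C(C)C)(CC=C(C)C)C(=O)[C@@]23C[C@H]4[C@@H](CC[C@@]4(C)O)[C@@](C)(OC2=O)C3
F3 | step 11 | (1S,3'R,3a'S,7'S,7a'R)-5-acetyl-3',4,7'-trihydroxy-3',7'-dimethyl-3,3-di(prop-2-en-1-yl)-1',2',3',3a',4',6',7',7a'-octahydrospiro[cyclohex-4-ene-1,5'-indene]-2,6-dione | CC(=O)C1=C(O)C(CC=C)(CC=C)C(=O)[C@@]2(C[C@H]3[C@@H](CC[C@@]3(C)O)[C@@](C)(O)C2)C1=O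
F4 | step 7 | dibenzyl 2-bromo-2-{[(1S,2R,5R)-2-hydroxy-2-methyl-5-(prop-1-en-2-yl)cyclopentyl]methyl}propanedioate | O=C(OCc1ccccc1)C(Br)(C(=O)OCc1ccccc1)C[C@@H]1[C@](C)(O)CC[C@H]1C(C)=C
F5 | step 7 | dibenzyl (3R,3aS,7aR)-7-bromo-3-hydroxy-3,7-dimethyl-1,2,3,3a,4,6,7,7a-octahydro-5H-indene-5,5-dicarboxylate (both C7 epimers) | O=C(OCc1ccccc1)C2(C(=O)OCc1ccccc1)C[C@H]3[C@@H](CC[C@@]3(C)O)C(C)(Br)C2
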